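**Retrosynthetic overview**

1. Locants: ring C1 (carries the side chain), C2 (O-angelate), C3 (OH), C4 (Me, epoxide), C5 (epoxide CH), C6 (CH2); side chain C7 (the =CH2 carbon), C8 (CH–O-angelate), C9, C10 (CHOH), C11 (CMe2OH). The oxirane is made last by C3–OH-directed epoxidation of C4=C5; before that, diol 15 receives both angelates (C2–O, C8–O) and the PMB and silyl groups are removed.
2. The C8 carbinol comes from a C8 ketone (CBS reduction), released by hydrolysis of bicyclic mixed ketal 13, in which C8 is bonded to the C2 oxygen.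
3. Key disconnection C1–C7: 13 comes from iodo ketal 12 by 5-exo vinyl-radical cyclisation onto C1 of the ring 1,3-diene (C1=C6–C5=C4); the allyl radical takes H at C6 and returns the C4=C5 alkene.
4. 12 is assembled by iodoketalisation of ring alcohol 3 (from toluene cis-dihydrodiol; C2 and C3 bought) with alkoxyallene 11 (from methyl (S)-glycidate, C10 bought, and methoxyallene).
5. Enabling feature: the cis array O–C2–C1–C7–C8 (C2 oxygen and C7 on the same ring face, C8 oxygenated) can be closed as a temporary cis-fused 2-methoxy-3-methylenetetrahydrofuran. Ring order: cyclohexadiene bought; tetrahydrofuran closed in step 7 and opened in step 8; oxirane closed in step 13.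

Key step: step 7

Assumption: (1S,2R)-3-methylcyclohexa-3,5-diene-1,2-diol (the microbial cis-dihydrodiol of toluene) is taken as a purchasable chiral-pool compound and is handled cold because it dehydrates and dimerises easily.

**Route**

Step 1
Reactants: 1 (1S,2R)-3-methylcyclohexa-3,5-diene-1,2-diol
Product: 2 (3aR,7aS)-2-(4-methoxyphenyl)-4-methyl-3a,7a-dihydro-1,3-benzodioxole (both epimers at the acetal carbon)
Conditions: 4-MeOC6H4CH(OMe)2, CSA (cat.), CH2Cl2, −20 °C
Reagents that add atoms: 4-methoxybenzaldehyde dimethyl acetal, COC(OC)c1ccc(OC)cc1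
Why: Acid-catalysed transacetalisation (cyclic p-methoxybenzylidene acetal formation) of the cis-1,2-diol is routine for arene cis-dihydrodiols at low temperature, touches no ring stereocentre, and the two acetal epimers converge in step 2.

Step 2
Reactants: 2 (3aR,7aS)-2-(4-methoxyphenyl)-4-methyl-3a,7a-dihydro-1,3-benzodioxole
Product: 3 (1S,6R)-6-[(4-methoxybenzyl)oxy]-5-methylcyclohexa-2,4-dien-1-ol (free OH on C2, PMB ether on C3 of the target numbering)
Conditions: DIBAL-H, CH2Cl2, −78 → 0 °C; Rochelle salt
Reagents that add atoms: none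
Why: Regioselective reductive acetal opening with DIBAL-H: aluminium should bind the less hindered acetal oxygen (remote from the methyl-bearing alkene carbon), that C–O bond breaks and hydride quenches the oxocarbenium ion, so the free hydroxyl appears at C2 and the PMB ether at the hindered C3 oxygen, with both stereocentres untouched.

Step 3
Reactants: 4 methyl (2S)-oxirane-2-carboxylate
Product: 6 2-[(2S)-oxiran-2-yl]propan-2-ol, via 1-[(2S)-oxiran-2-yl]ethan-1-one 5 (not isolated)
Conditions: MeMgCl (2.2 equiv), THF, −78 → −20 °C; aq. NH4Cl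
Reagents that add atoms: methylmagnesium chloride, C[Mg]Cl
Why: Double Grignard addition to the ester through the methyl ketone is faster at low temperature than epoxide opening (the chloride reagent limits halohydrin formation), and the stereocentre is not involved.

Step 4
Reactants: 6 2-[(2S)-oxiran-2-yl]propan-2-ol
Product: 7 triethyl({2-[(2S)-oxiran-2-yl]propan-2-yl}oxy)silane
Conditions: TESOTf, 2,6-lutidine, CH2Cl2, −78 °C
Reagents that add atoms: triethylsilyl triflate, CC[Si](CC)(CC)OS(=O)(=O)C(F)(F)F
Why: Silyl triflate/2,6-lutidine silylation is the standard way to cap a tertiary alcohol and is fast at −78 °C, where the epoxide should not be opened.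

Step 5
Reactants: 7 triethyl({2-[(2S)-oxiran-2-yl]propan-2-yl}oxy)silane; 8 methoxyallene (1-methoxypropa-1,2-diene)
Product: 11 (5S)-5-[(tert-butyldimethylsilyl)oxy]-3-methoxy-6-methyl-6-[(triethylsilyl)oxy]hepta-1,2-diene, via 1-lithio-1-methoxyallene 9 (not isolated), via lithium alkoxide of the ring-opened epoxide 10 (not isolated)
Conditions: n-BuLi, THF, −40 °C; then 7, DMPU, −40 → 0 °C; then TBSOTf, −78 → 0 °C
Reagents that add atoms: tert-butyldimethylsilyl triflate, CC(C)(C)[Si](C)(C)OS(=O)(=O)C(F)(F)F
Why: Methoxyallene is lithiated at its oxygen-bearing carbon, the allenyllithium opens the monosubstituted epoxide at the CH2 terminus in an SN2 reaction (stereocentre untouched), and the lithium alkoxide is silylated in the same flask, which avoids any acidic handling of the acid-labile alkoxyallene.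

Step 6
Reactants: 3 (1S,6R)-6-[(4-methoxybenzyl)oxy]-5-methylcyclohexa-2,4-dien-1-ol; 11 (5S)-5-[(tert-butyldimethylsilyl)oxy]-3-methoxy-6-methyl-6-[(triethylsilyl)oxy]hepta-1,2-diene
Product: 12 (5S)-5-[(tert-butyldimethylsilyl)oxy]-2-iodo-3-methoxy-3-{[(1S,6R)-6-[(4-methoxybenzyl)oxy]-5-methylcyclohexa-2,4-dien-1-yl]oxy}-6-methyl-6-[(triethylsilyl)oxy]hept-1-ene (both epimers at the ketal carbon)
Conditions: NIS, 2,6-di-tert-butylpyridine, CH2Cl2, −78 → −40 °C
Reagents that add atoms: N-iodosuccinimide, O=C1CCC(=O)N1I
Why: Iodoalkoxylation of an alkoxyallene (Ueno–Stork-type haloacetalisation): iodonium should attack the central carbon of the electron-rich allenyl ether far faster than the ring diene, and the methoxy-stabilised oxocarbenium ion is captured by the only free hydroxyl of 3, giving the 2-iodoallyl mixed ketal as two inconsequential ketal epimers.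

Step 7
Reactants: 12 the 2-iodoallyl mixed ketal from step 6
Product: 13 (3aR,7R,7aS)-2-{(2S)-2-[(tert-butyldimethylsilyl)oxy]-3-methyl-3-[(triethylsilyl)oxy]butyl}-2-methoxy-7-[(4-methoxybenzyl)oxy]-6-methyl-3-methylidene-2,3,3a,4,7,7a-hexahydro-1-benzofuran (both epimers at C2 of the benzofuran; C3a is C1 of the target)
Conditions: Bu3SnH (syringe pump), Et3B, air, PhMe (0.01 M), 0 °C → rt
Reagents that add atoms: none
Why: Iodine abstraction by the stannyl radical gives the σ-vinyl radical at C7, which adds to C1, the terminus of the ring diene, and the resulting C6–C5–C4 allyl radical takes a hydrogen atom from Bu3SnH. The closest known reaction type is the Ueno–Stork haloacetal radical cyclisation in its vinyl-radical (2-haloallyl acetal) form, here ending on a 1,3-diene. The tetrahydrofuran ring (O, C8, C7, C1, C2) closes in the 5-exo-trig mode. The new stereocentre C1 is controlled by the tether: the radical hangs from the C2 oxygen and a five-membered ring can only be cis-fused to the cyclohexene, so C7 is delivered to the face of C1 that carries the C2 (and C3) oxygen. The step needs regioselectivity twice and chemoselectivity once: attack at C1 rather than C6 is secured by the 5-exo geometry and the allylic stabilisation of the product radical, hydrogen transfer to C6 rather than C4 by the hindrance at the methyl-bearing C4 next to the PMB ether and by formation of the trisubstituted C4=C5 alkene, and cyclisation before reduction by the high rate of vinyl-radical addition to a diene at low stannane concentration.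

Step 8
Reactants: 13 the bicyclic mixed ketal from step 7
Product: 14 (5S)-5-[(tert-butyldimethylsilyl)oxy]-2-[(1R,5R,6S)-6-hydroxy-5-[(4-methoxybenzyl)oxy]-4-methylcyclohex-3-en-1-yl]-6-methyl-6-[(triethylsilyl)oxy]hept-1-en-3-one
Conditions: PPTS (cat.), acetone–H2O (10:1), rt
Reagents that add atoms: water, O
Why: Acid-catalysed ketal hydrolysis: the 2-methoxytetrahydrofuran ketal next to the exocyclic alkene ionises far more easily than the PMB ether or the hindered silyl ethers, so mild aqueous PPTS should release the C2 hydroxyl and the C8 enone (in equilibrium with its cyclic hemiketal) without affecting C1.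

Step 9
Reactants: 14 the γ-hydroxy enone from step 8
Product: 15 (3S,5S)-5-[(tert-butyldimethylsilyl)oxy]-2-[(1R,5R,6S)-6-hydroxy-5-[(4-methoxybenzyl)oxy]-4-methylcyclohex-3-en-1-yl]-6-methyl-6-[(triethylsilyl)oxy]hept-1-en-3-ol
Conditions: (R)-Me-CBS, catecholborane, PhMe, −78 °C
Reagents that add atoms: none
Why: Corey–Bakshi–Shibata reduction with catecholborane reduces enones 1,2, and with the (R)-oxazaborolidine the α-branched alkenyl group acts as the large substituent, so hydride is delivered under reagent control to give the (S)-carbinol at C8, anti to the C10 silyloxy group.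

Step 10
Reactants: 15 the C2,C8-diol from step 9
Product: 16 the bis-angelate of 15: (Z)-2-methylbut-2-enoate esters on the ring C2 oxygen and on the C8 oxygen, C3 still PMB-protected, C10 OTBS, C11 OTES, all configurations as in 15
Conditions: angelic acid, 2,4,6-Cl3C6H2COCl, Et3N, PhMe, rt; then 15, PhMe, 80 °C
Reagents that add atoms: angelic acid ((Z)-2-methylbut-2-enoic acid), C/C=C(/C)C(=O)O
Why: Mixed-anhydride (Yamaguchi-type) esterification without a nucleophilic amine catalyst acylates both secondary hydroxyls at oxygen (no stereocentre is touched) and is the protocol known to give angelates without Z to E isomerisation to tiglates.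

Step 11
Reactants: 16 the bis-angelate PMB ether
Product: 17 the C3 alcohol: 16 with the PMB ether replaced by a free hydroxyl (allylic to C4=C5, cis to the C2 angelate)
Conditions: DDQ, CH2Cl2–pH 7 buffer (10:1), 0 °C
Reagents that add atoms: none
Why: Oxidative cleavage of the p-methoxybenzyl ether with DDQ (hydride abstraction from the electron-rich benzylic position, then hydrolysis) is orthogonal to the esters, silyl ethers and alkenes.

Step 12
Reactants: 17 the bis-silyl ether
Product: 18 the triol: ring C3–OH, side-chain C10–OH and C11–OH free, angelates on C2–O and C8–O, alkenes C4=C5 and C7=CH2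
Conditions: HF·pyridine, pyridine, THF, 0 °C → rt
Reagents that add atoms: none
Why: Fluoride-mediated desilylation with pyridine-buffered HF·pyridine removes the TBS and the tertiary TES ether under mildly acidic conditions in which the angelates should neither migrate nor isomerise.

Step 13
Reactants: 18 the triol
Product: 19 CNP0189369.2 (target; ring C1 R, C2 S, C3 S, C4 S, C5 R; side chain C8 S, C10 S)
Conditions: VO(acac)2 (cat.), t-BuOOH, CH2Cl2, 0 °C → rt
Reagents that add atoms: tert-butyl hydroperoxide, CC(C)(C)OO
Why: Vanadium-catalysed hydroxyl-directed epoxidation (Sharpless VO(acac)2/TBHP) delivers oxygen to the trisubstituted C4=C5 alkene from the face of the allylic C3 hydroxyl, setting C4 and C5 syn to it, while the 1,1-disubstituted alkene (allylic ester, only a bishomoallylic hydroxyl) and the electron-poor angelate alkenes should react much more slowly.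

**Compound list**

1 | (1S,2R)-3-methylcyclohexa-3,5-diene-1,2-diol | CC1=CC=C[C@H](O)[C@@H]1O | starting material
2 | (3aR,7aS)-2-(4-methoxyphenyl)-4-methyl-3a,7a-dihydro-1,3-benzodioxole (acetal epimers) | CC1=CC=C[C@@H]2OC(c3ccc(OC)cc3)O[C@H]12 | intermediate
3 | (1S,6R)-6-[(4-methoxybenzyl)oxy]-5-methylcyclohexa-2,4-dien-1-ol | CC1=CC=C[C@H](O)[C@@H]1OCc1ccc(OC)cc1 | intermediate
4 | methyl (2S)-oxirane-2-carboxylate | COC(=O)[C@@H]1CO1 | starting material
5 | 1-[(2S)-oxiran-2-yl]ethan-1-one | CC(=O)[C@@H]1CO1 | intermediate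
6 | 2-[(2S)-oxiran-2-yl]propan-2-ol | CC(C)(O)[C@@H]1CO1 | intermediate
7 | triethyl({2-[(2S)-oxiran-2-yl]propan-2-yl}oxy)silane | CC[Si](CC)(CC)OC(C)(C)[C@@H]1CO1 | intermediate
8 | methoxyallene (1-methoxypropa-1,2-diene) | COC=C=C | starting material
9 | 1-lithio-1-methoxyallene | [Li]C(OC)=C=C | intermediate
10 | lithium (5S)-3-methoxy-6-methyl-6-[(triethylsilyl)oxy]hepta-1,2-dien-5-olate | C=C=C(OC)C[C@H](O[Li])C(C)(C)O[Si](CC)(CC)CC | intermediate
11 | (5S)-5-[(tert-butyldimethylsilyl)oxy]-3-methoxy-6-methyl-6-[(triethylsilyl)oxy]hepta-1,2-diene | C=C=C(OC)C[C@H](O[Si](C)(C)C(C)(C)C)C(C)(C)O[Si](CC)(CC)CC | intermediate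
12 | 2-iodoallyl mixed methyl ketal of 3 and 11 (ketal epimers) | CC1=CC=C[C@H](OC(OC)(C(I)=C)C[C@H](O[Si](C)(C)C(C)(C)C)C(C)(C)O[Si](CC)(CC)CC)[C@@H]1OCc1ccc(OC)cc1 | intermediate
13 | (3aR,7R,7aS)-2-methoxy-3-methylidene-hexahydro-1-benzofuran ketal (cis-fused, ketal epimers) | C=C1[C@H]2CC=C(C)[C@@H](OCc3ccc(OC)cc3)[C@H]2OC1(OC)C[C@H](O[Si](C)(C)C(C)(C)C)C(C)(C)O[Si](CC)(CC)CC | intermediate
14 | (5S)-5-TBSO-2-[(1R,5R,6S)-6-hydroxy-5-(PMB-oxy)-4-methylcyclohex-3-en-1-yl]-6-methyl-6-TESO-hept-1-en-3-one | C=C([C@H]1CC=C(C)[C@@H](OCc2ccc(OC)cc2)[C@H]1O)C(=O)C[C@H](O[Si](C)(C)C(C)(C)C)C(C)(C)O[Si](CC)(CC)CC | intermediate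
15 | (3S,5S)-5-TBSO-2-[(1R,5R,6S)-6-hydroxy-5-(PMB-oxy)-4-methylcyclohex-3-en-1-yl]-6-methyl-6-TESO-hept-1-en-3-ol | C=C([C@H]1CC=C(C)[C@@H](OCc2ccc(OC)cc2)[C@H]1O)[C@@H](O)C[C@H](O[Si](C)(C)C(C)(C)C)C(C)(C)O[Si](CC)(CC)CC | intermediate
16 | bis-angelate of 15 (C2–O and C8–O) | C=C([C@H]1CC=C(C)[C@@H](OCc2ccc(OC)cc2)[C@H]1OC(=O)/C(C)=C\C)[C@@H](OC(=O)/C(C)=C\C)C[C@H](O[Si](C)(C)C(C)(C)C)C(C)(C)O[Si](CC)(CC)CC | intermediate
17 | bis-angelate with free C3–OH, C10 OTBS, C11 OTES | C=C([C@H]1CC=C(C)[C@@H](O)[C@H]1OC(=O)/C(C)=C\C)[C@@H](OC(=O)/C(C)=C\C)C[C@H](O[Si](C)(C)C(C)(C)C)C(C)(C)O[Si](CC)(CC)CC | intermediate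
18 | bis-angelate triol (C3–OH, C10–OH, C11–OH), C4=C5 alkene | C=C([C@H]1CC=C(C)[C@@H](O)[C@H]1OC(=O)/C(C)=C\C)[C@@H](OC(=O)/C(C)=C\C)C[C@H](O)C(C)(C)O | intermediate
19 | CNP0189369.2 | C=C([C@H](C[C@H](O)C(C)(C)O)OC(=O)/C(C)=C\C)[C@H]1C[C@H]2O[C@@]2(C)[C@@H](O)[C@H]1OC(=O)/C(C)=C\C | target

**Step count**

Total steps: 13. Longest linear sequence: 11 steps (4 → 6 → 7 → 11 → 12 → 13 → 14 → 15 → 16 → 17 → 18 → 19).

**Steps most likely to fail**

Step 7 (radical cyclisation). The vinyl radical may be reduced before it closes, hydrogen may be delivered to the wrong end (C4) of the allyl radical, or the sensitive dienyl diether may be lost by aromatising elimination or dimerisation during the slow addition. The fallback sets out from 12 and replaces the radical chain by an organopalladium sequence: Pd(OAc)2, PPh3, HCO2Na, Et4NCl, DMF, 60 °C. Oxidative addition into the vinyl iodide, 5-exo syn-carbopalladation of C1=C6 (again cis because of the tether) and formate reduction of the π-allylpalladium intermediate at its less hindered terminus C6 (a reductive Heck cyclisation) should lead directly back to 13. No new compound is made.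

Step 6 (iodoketalisation). Electrophilic iodine may attack the ring diene or the anisyl ring, the hindered tertiary oxocarbenium ion may be captured too slowly by the secondary alcohol, or the allene may decompose under adventitious acid. The fallback sets out from 11 and separates the iodination from the diene. NIS in MeOH–CH2Cl2 with 2,6-lutidine at −78 °C should convert 11 into the dimethyl ketal (5S)-5-[(tert-butyldimethylsilyl)oxy]-2-iodo-3,3-dimethoxy-6-methyl-6-[(triethylsilyl)oxy]hept-1-ene F1. An acid-catalysed ketal exchange of F1 with alcohol 3 (PPTS cat., benzene, 5 Å molecular sieves to take up methanol) then returns to the route at 12.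

Step 9 (CBS reduction). Facial selectivity at C8 may be poor (mismatch between catalyst and the bias from C1 and C10, or interference by the boron-bound C2 hydroxyl or the hemiketal form), or conjugate reduction may compete. The fallback sets out from 14 and turns the problem into an inversion. Reduction with the (S)-oxazaborolidine (or any reductant found to favour that face) gives the C8-epimeric diol (3R,5S)-5-TBSO-2-[(1R,5R,6S)-6-hydroxy-5-(PMB-oxy)-4-methylcyclohex-3-en-1-yl]-6-methyl-6-TESO-hept-1-en-3-ol F2. Mitsunobu esterification with angelic acid (PPh3, DIAD, THF, 0 °C) at the more accessible allylic hydroxyl then inverts C8 and installs the first angelate, giving the (3S)-mono-angelate with free ring C2–OH F3. Acylation of the remaining C2 hydroxyl under the conditions of step 10 returns to the route at 16.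

Further compounds
F0 | step 7 | none | none
F1 | step 6 | (5S)-5-[(tert-butyldimethylsilyl)oxy]-2-iodo-3,3-dimethoxy-6-methyl-6-[(triethylsilyl)oxy]hept-1-ene | C=C(I)C(OC)(OC)C[C@H](O[Si](C)(C)C(C)(C)C)C(C)(C)O[Si](CC)(CC)CC
F2 | step 9 | (3R,5S)-5-TBSO-2-[(1R,5R,6S)-6-hydroxy-5-(PMB-oxy)-4-methylcyclohex-3-en-1-yl]-6-methyl-6-TESO-hept-1-en-3-ol (C8 epimer of 15) | C=C([C@H]1CC=C(C)[C@@H](OCc2ccc(OC)cc2)[C@H]1O)[C@H](O)C[C@H](O[Si](C)(C)C(C)(C)C)C(C)(C)O[Si](CC)(CC)CC
F3 | step 9 | (3S)-C8 mono-angelate of 15 with free ring C2–OH | C=C([C@H]1CC=C(C)[C@@H](OCc2ccc(OC)cc2)[C@H]1O)[C@@H](OC(=O)/C(C)=C\C)C[C@H](O[Si](C)(C)C(C)(C)C)C(C)(C)O[Si](CC)(CC)CC
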